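**Retrosynthetic overview**

- The strategy rests on the 3,4-dihydro-2H-pyran (O1, C2 with CH3, C3 with CHO, C4 with the CH2CO2R arm, C5 with CO2Me, C6). Its O1–C2 bond is β to the C3 formyl group, so the ring is the oxa-Michael adduct of a C5=C6–OH formylacetate enol and a C3 (E)-ethylidene enal; opening it leaves C4 as the only stereocentre.
- The pyran is the only ring made (step 13); the catechol is unveiled afterwards (step 14).
- The enol is released last by Fukuyama reduction of a malonyl S-ethyl thioester (latent C6 formyl), because a late Claisen formylation could not tell the two CH2CO2R groups apart. The ethylidene comes from crossed aldol condensation of the C3 acetaldehyde arm with acetaldehyde.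
- C4 is set by an iminium-catalysed Michael addition of S-ethyl O-methyl thiomalonate to (E)-5-silyloxypent-2-enal. The aldehyde so formed becomes the hydroxytyrosyl acetate arm (Pinnick, Steglich); the silyloxyethyl arm becomes C3 and its formyl group.

Key step: step 13

Remark: the malonyl carbon (future C5) of 8, 9, 13–15, 17 and 18 bears an acidic hydrogen and is carried as an inconsequential pair of epimers (drawn without configuration); it becomes sp2 in step 12. TBSO = tert-butyldimethylsilyloxy.

**Route**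

Step 1
Reactants: 1 but-3-en-1-ol
Product: 2 tert-butyl(but-3-en-1-yloxy)dimethylsilane
Conditions: TBSCl, imidazole, CH2Cl2, 0 °C to rt
Reagents that add atoms: tert-butyldimethylsilyl chloride, CC(C)(C)[Si](C)(C)Cl
Why: Imidazole-promoted silylation of the primary alcohol gives a TBS ether that survives the metathesis, Michael, oxidation and esterification steps.

Step 2
Reactants: 2 tert-butyl(but-3-en-1-yloxy)dimethylsilane; 3 (E)-but-2-enal (crotonaldehyde)
Product: 4 (2E)-5-(TBSO)pent-2-enal
Conditions: 3 (5 equiv), second-generation Hoveyda–Grubbs catalyst (3 mol%), CH2Cl2, 40 °C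
Reagents that add atoms: none
Why: Olefin cross-metathesis between the terminal alkene and excess crotonaldehyde expels propene and gives the conjugated enal as the thermodynamically favoured E isomer.

Step 3
Reactants: 5 methyl 3-chloro-3-oxopropanoate; 6 ethanethiol
Product: 7 methyl 3-(ethylsulfanyl)-3-oxopropanoate (S-ethyl O-methyl thiomalonate)
Conditions: pyridine, CH2Cl2, 0 °C
Reagents that add atoms: none
Why: Acyl substitution of the acid chloride by the thiol (pyridine as HCl acceptor) gives the mixed thiomalonate, whose thioester is the latent C6 formyl group.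

Step 4
Reactants: 4 (2E)-5-(TBSO)pent-2-enal; 7 methyl 3-(ethylsulfanyl)-3-oxopropanoate
Product: 8 methyl (3R)-5-(TBSO)-2-[(ethylsulfanyl)carbonyl]-3-(2-oxoethyl)pentanoate
Conditions: (S)-α,α-diphenylprolinol trimethylsilyl ether (10 mol%), PhCO2H (10 mol%), EtOH, 0 °C to rt
Reagents that add atoms: none
Why: Iminium-catalysed Michael addition (Jørgensen–Hayashi catalysis): the diphenyl(trimethylsilyloxy)methyl group shields one face of the s-trans E-iminium ion of 4, so the thiomalonate carbon adds to the open face of the β-carbon and sets the centre that becomes C4 of the pyran (3R here; 4S in the target only because the CIP priorities change).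

Step 5
Reactants: 8 methyl (3R)-5-(TBSO)-2-[(ethylsulfanyl)carbonyl]-3-(2-oxoethyl)pentanoate
Product: 9 (3R)-5-(TBSO)-3-{1-[(ethylsulfanyl)carbonyl]-2-methoxy-2-oxoethyl}pentanoic acid
Conditions: NaClO2, NaH2PO4, 2-methylbut-2-ene, t-BuOH/H2O, 0 °C to rt
Reagents that add atoms: sodium chlorite, [Na+].[O-]Cl=O
Why: Pinnick oxidation turns the saturated aldehyde into the acid at pH 3–4 without touching the thioester, the silyl ether or the β-stereocentre, 2-methylbut-2-ene trapping the hypochlorous acid that could otherwise chlorinate the malonyl position.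

Step 6
Reactants: 10 hydroxytyrosol
Product: 11 3,4-bis(TBSO)-1-[2-(TBSO)ethyl]benzene
Conditions: TBSCl (3.5 equiv), imidazole, DMF, rt
Reagents that add atoms: tert-butyldimethylsilyl chloride, CC(C)(C)[Si](C)(C)Cl
Why: Exhaustive imidazole-promoted silylation covers both phenols and the alcohol, which prepares a selective release of the alcohol alone.

Step 7
Reactants: 11 3,4-bis(TBSO)-1-[2-(TBSO)ethyl]benzene
Product: 12 2-[3,4-bis(TBSO)phenyl]ethanol
Conditions: 48% aq. HF, MeCN/CH2Cl2, 0 °C
Reagents that add atoms: none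
Why: Acidic fluoride cleaves a primary alkyl silyl ether far faster than aryl silyl ethers (the reverse of the order under basic fluoride), so this chemoselective desilylation should free only the alcohol.

Step 8
Reactants: 9 (3R)-5-(TBSO)-3-{1-[(ethylsulfanyl)carbonyl]-2-methoxy-2-oxoethyl}pentanoic acid; 12 2-[3,4-bis(TBSO)phenyl]ethanol
Product: 13 methyl (3R)-3-{2-[2-(3,4-bis(TBSO)phenyl)ethoxy]-2-oxoethyl}-5-(TBSO)-2-[(ethylsulfanyl)carbonyl]pentanoate
Conditions: EDC·HCl, DMAP (cat.), CH2Cl2, 0 °C to rt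
Reagents that add atoms: none
Why: Steglich esterification (carbodiimide activation, DMAP acyl transfer) joins acid and primary alcohol under conditions too mild to disturb the thioester or the aryl silyl ethers.

Step 9
Reactants: 13 methyl (3R)-3-{2-[2-(3,4-bis(TBSO)phenyl)ethoxy]-2-oxoethyl}-5-(TBSO)-2-[(ethylsulfanyl)carbonyl]pentanoate
Product: 14 methyl (3R)-3-{2-[2-(3,4-bis(TBSO)phenyl)ethoxy]-2-oxoethyl}-2-[(ethylsulfanyl)carbonyl]-5-hydroxypentanoate
Conditions: 48% aq. HF, MeCN, 0 °C; crude used at once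
Reagents that add atoms: none
Why: The same alkyl-over-aryl selectivity of acidic fluoride unveils the primary alcohol of the future C3 arm, which is oxidised at once so that δ-lactonisation onto the neighbouring esters has no time to occur.

Step 10
Reactants: 14 methyl (3R)-3-{2-[2-(3,4-bis(TBSO)phenyl)ethoxy]-2-oxoethyl}-2-[(ethylsulfanyl)carbonyl]-5-hydroxypentanoate
Product: 15 methyl (3R)-3-{2-[2-(3,4-bis(TBSO)phenyl)ethoxy]-2-oxoethyl}-2-[(ethylsulfanyl)carbonyl]-5-oxopentanoate
Conditions: DMP, CH2Cl2, 0 °C to rt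
Reagents that add atoms: none
Why: Dess–Martin oxidation converts the primary alcohol into the aldehyde under neutral conditions that leave the thioester, the malonyl C–H and the silyl ethers alone.

Step 11
Reactants: 15 methyl (3R)-3-{2-[2-(3,4-bis(TBSO)phenyl)ethoxy]-2-oxoethyl}-2-[(ethylsulfanyl)carbonyl]-5-oxopentanoate; 16 acetaldehyde
Product: 18 methyl (3R,4E)-3-{2-[2-(3,4-bis(TBSO)phenyl)ethoxy]-2-oxoethyl}-2-[(ethylsulfanyl)carbonyl]-4-formylhex-4-enoate, via β-hydroxy aldehyde aldol adduct 17 (not isolated)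
Conditions: 16 (5 equiv, slow addition), pyrrolidine (20 mol%), PhCO2H (20 mol%), CH2Cl2, 0 °C to rt
Reagents that add atoms: none
Why: Amine-catalysed crossed aldol condensation: the enamine of 15 adds to the more electrophilic acetaldehyde and aldol 17 dehydrates through the iminium/dienamine manifold to the conjugated (E)-2-ethylidene aldehyde (formyl trans to methyl, the tiglaldehyde-type thermodynamic isomer), the hindered malonyl C–H staying a spectator.

Step 12
Reactants: 18 methyl (3R,4E)-3-{2-[2-(3,4-bis(TBSO)phenyl)ethoxy]-2-oxoethyl}-2-[(ethylsulfanyl)carbonyl]-4-formylhex-4-enoate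
Product: 19 methyl (2Z,3S,4E)-3-{2-[2-(3,4-bis(TBSO)phenyl)ethoxy]-2-oxoethyl}-4-formyl-2-(hydroxymethylidene)hex-4-enoate
Conditions: Et3SiH, 10% Pd/C, acetone, 0 °C to rt; filtered, used crude
Reagents that add atoms: none
Why: Fukuyama reduction: palladium inserts into the acyl–sulfur bond and the silane delivers hydride, so the thioester alone becomes an aldehyde, which rests as the hydrogen-bonded Z enol (a vinylogous acid), while oxo esters, the hindered trisubstituted enal and the aryl silyl ethers should be spared in an aprotic medium.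

Step 13
Reactants: 19 methyl (2Z,3S,4E)-3-{2-[2-(3,4-bis(TBSO)phenyl)ethoxy]-2-oxoethyl}-4-formyl-2-(hydroxymethylidene)hex-4-enoate
Product: 21 methyl (2S,3S,4S)-4-{2-[2-(3,4-bis(TBSO)phenyl)ethoxy]-2-oxoethyl}-3-formyl-2-methyl-3,4-dihydro-2H-pyran-5-carboxylate, via ring-closed C3 enol 20 (not isolated)
Conditions: Et3N (0.3 equiv), CH2Cl2 (0.02 M), 0 °C to rt; pH 7 buffer
Reagents that add atoms: none
Why: Triethylamine deprotonates the vinylogous acid of 19 and the enolate oxygen (the future O1) adds to C2, the β-carbon of the (E)-ethylidene enal, forming the O1–C2 bond and closing the dihydropyran in the 6-endo-trig mode to the C3 enol(ate) 20, which is then protonated at C3. The closest known reaction type is the intramolecular oxa-Michael addition of a β-dicarbonyl enol to an enal, the recyclisation that secoiridoid enol dialdehydes undergo once their acetal is opened. Ring closure (retro-oxa-Michael through the C3 enolate) and C3 protonation are both reversible under the amine, so C2 and C3 are set under thermodynamic control by the fixed C4 centre: the C4 acetate arm sits pseudoaxial to escape A(1,2) strain with the C5 ester, the C2 methyl then prefers the equatorial site (axial would be syn-diaxial to that arm) and the C3 formyl the axial site anti to the arm, which together is the 2S,3S,4S isomer. The step needs 1,4- over 1,2-addition and diastereoselection at C2 and C3; the 1,2-adduct (a lactol from attack at the formyl carbon) is a hemiacetal that reopens, whereas the oxa-Michael adduct keeps the vinylogous carbonate conjugation and is the sink, and C4, which has no acidic hydrogen, cannot epimerise.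

Step 14
Reactants: 21 methyl (2S,3S,4S)-4-{2-[2-(3,4-bis(TBSO)phenyl)ethoxy]-2-oxoethyl}-3-formyl-2-methyl-3,4-dihydro-2H-pyran-5-carboxylate
Product: 22 methyl (2S,3S,4S)-4-{2-[2-(3,4-dihydroxyphenyl)ethoxy]-2-oxoethyl}-3-formyl-2-methyl-3,4-dihydro-2H-pyran-5-carboxylate (target)
Conditions: TBAF, AcOH (1:1), THF, 0 °C
Reagents that add atoms: none
Why: Fluoride cleaves aryl silyl ethers rapidly, and buffering with acetic acid keeps the medium too weakly basic for retro-oxa-Michael opening or C3 epimerisation of the β-alkoxy aldehyde or for oxidation of the catechol.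

**Compound list**

1 | but-3-en-1-ol | C=CCCO | starting material
2 | tert-butyl(but-3-en-1-yloxy)dimethylsilane | C=CCCO[Si](C)(C)C(C)(C)C | intermediate
3 | (E)-but-2-enal (crotonaldehyde) | C/C=C/C=O | starting material
4 | (2E)-5-(TBSO)pent-2-enal | O=C/C=C/CCO[Si](C)(C)C(C)(C)C | intermediate
5 | methyl 3-chloro-3-oxopropanoate | COC(=O)CC(=O)Cl | starting material
6 | ethanethiol | CCS | starting material
7 | methyl 3-(ethylsulfanyl)-3-oxopropanoate | COC(=O)CC(=O)SCC | intermediate
8 | methyl (3R)-5-(TBSO)-2-[(ethylsulfanyl)carbonyl]-3-(2-oxoethyl)pentanoate, C2 epimers | COC(=O)C(C(=O)SCC)[C@@H](CC=O)CCO[Si](C)(C)C(C)(C)C | intermediate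
9 | (3R)-5-(TBSO)-3-{1-[(ethylsulfanyl)carbonyl]-2-methoxy-2-oxoethyl}pentanoic acid | COC(=O)C(C(=O)SCC)[C@@H](CC(=O)O)CCO[Si](C)(C)C(C)(C)C | intermediate
10 | hydroxytyrosol, 2-(3,4-dihydroxyphenyl)ethanol | OCCc1ccc(O)c(O)c1 | starting material
11 | 3,4-bis(TBSO)-1-[2-(TBSO)ethyl]benzene | CC(C)(C)[Si](C)(C)OCCc1ccc(O[Si](C)(C)C(C)(C)C)c(O[Si](C)(C)C(C)(C)C)c1 | intermediate
12 | 2-[3,4-bis(TBSO)phenyl]ethanol | OCCc1ccc(O[Si](C)(C)C(C)(C)C)c(O[Si](C)(C)C(C)(C)C)c1 | intermediate
13 | methyl (3R)-3-{2-[2-(3,4-bis(TBSO)phenyl)ethoxy]-2-oxoethyl}-5-(TBSO)-2-[(ethylsulfanyl)carbonyl]pentanoate | COC(=O)C(C(=O)SCC)[C@@H](CC(=O)OCCc1ccc(O[Si](C)(C)C(C)(C)C)c(O[Si](C)(C)C(C)(C)C)c1)CCO[Si](C)(C)C(C)(C)C | intermediate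
14 | methyl (3R)-3-{2-[2-(3,4-bis(TBSO)phenyl)ethoxy]-2-oxoethyl}-2-[(ethylsulfanyl)carbonyl]-5-hydroxypentanoate | COC(=O)C(C(=O)SCC)[C@@H](CC(=O)OCCc1ccc(O[Si](C)(C)C(C)(C)C)c(O[Si](C)(C)C(C)(C)C)c1)CCO | intermediate
15 | methyl (3R)-3-{2-[2-(3,4-bis(TBSO)phenyl)ethoxy]-2-oxoethyl}-2-[(ethylsulfanyl)carbonyl]-5-oxopentanoate | COC(=O)C(C(=O)SCC)[C@@H](CC(=O)OCCc1ccc(O[Si](C)(C)C(C)(C)C)c(O[Si](C)(C)C(C)(C)C)c1)CC=O | intermediate
16 | acetaldehyde | CC=O | starting material
17 | aldol adduct, methyl (3S)-3-{2-[2-(3,4-bis(TBSO)phenyl)ethoxy]-2-oxoethyl}-2-[(ethylsulfanyl)carbonyl]-4-formyl-5-hydroxyhexanoate (C3 spatially as in 15; C4/C5 diastereomers) | COC(=O)C(C(=O)SCC)[C@@H](CC(=O)OCCc1ccc(O[Si](C)(C)C(C)(C)C)c(O[Si](C)(C)C(C)(C)C)c1)C(C=O)C(C)O | intermediate (not isolated)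
18 | methyl (3R,4E)-3-{2-[2-(3,4-bis(TBSO)phenyl)ethoxy]-2-oxoethyl}-2-[(ethylsulfanyl)carbonyl]-4-formylhex-4-enoate | COC(=O)C(C(=O)SCC)[C@@H](CC(=O)OCCc1ccc(O[Si](C)(C)C(C)(C)C)c(O[Si](C)(C)C(C)(C)C)c1)/C(C=O)=C\C | intermediate
19 | methyl (2Z,3S,4E)-3-{2-[2-(3,4-bis(TBSO)phenyl)ethoxy]-2-oxoethyl}-4-formyl-2-(hydroxymethylidene)hex-4-enoate (key-step precursor) | COC(=O)/C(=C\O)[C@@H](CC(=O)OCCc1ccc(O[Si](C)(C)C(C)(C)C)c(O[Si](C)(C)C(C)(C)C)c1)/C(C=O)=C\C | intermediate
20 | methyl (2S,4S)-4-{2-[2-(3,4-bis(TBSO)phenyl)ethoxy]-2-oxoethyl}-3-(hydroxymethylidene)-2-methyl-3,4-dihydro-2H-pyran-5-carboxylate (C3 enol) | COC(=O)C1=CO[C@@H](C)C(=CO)[C@@H]1CC(=O)OCCc1ccc(O[Si](C)(C)C(C)(C)C)c(O[Si](C)(C)C(C)(C)C)c1 | intermediate (not isolated)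
21 | methyl (2S,3S,4S)-4-{2-[2-(3,4-bis(TBSO)phenyl)ethoxy]-2-oxoethyl}-3-formyl-2-methyl-3,4-dihydro-2H-pyran-5-carboxylate | COC(=O)C1=CO[C@@H](C)[C@@H](C=O)[C@@H]1CC(=O)OCCc1ccc(O[Si](C)(C)C(C)(C)C)c(O[Si](C)(C)C(C)(C)C)c1 | intermediate
22 | methyl (2S,3S,4S)-4-{2-[2-(3,4-dihydroxyphenyl)ethoxy]-2-oxoethyl}-3-formyl-2-methyl-3,4-dihydro-2H-pyran-5-carboxylate | COC(=O)C1=CO[C@@H](C)[C@@H](C=O)[C@@H]1CC(=O)OCCc1ccc(O)c(O)c1 | target

**Step count**

Total step count: 14.
Longest linear sequence: 11 steps (1, 2, 4, 5, 8, 9, 10, 11, 12, 13, 14, from but-3-en-1-ol).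

**Steps most likely to fail**

Step 11 (crossed aldol condensation). Self-condensation and oligomerisation of acetaldehyde may outrun the crossed reaction. The thioester may also acylate the secondary amine, and the enamine of 15 may expel the thiomalonate (retro-Michael), which would erode C4. Fallback, setting out from 15: a Mannich-type α-methylenation (aqueous formaldehyde 1.1 equiv, pyrrolidine/propionic acid 10 mol%, i-PrOH, 45 °C, short contact time) should give the 2-substituted acrolein methyl (3R)-3-{2-[2-(3,4-bis(TBSO)phenyl)ethoxy]-2-oxoethyl}-2-[(ethylsulfanyl)carbonyl]-4-formylpent-4-enoate F1. Olefin cross-metathesis of F1 with excess (Z)-but-2-ene (second-generation Hoveyda–Grubbs catalyst, CH2Cl2, 40 °C, sealed vessel) should then install the ethylidene as the favoured E isomer, and the route is rejoined at 18.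

Step 12 (Fukuyama reduction). The palladium/silane couple may reduce the ethylidene enal by conjugate hydrosilylation, or the reduction may stall through sulfur poisoning of the metal surface. Fallback, setting out from 15: the thioester is reduced before any alkene is present (Et3SiH, 10% Pd/C, acetone). The formylacetate enol then closes on the saturated aldehyde to the lactol methyl (4R)-4-{2-[2-(3,4-bis(TBSO)phenyl)ethoxy]-2-oxoethyl}-2-hydroxy-3,4-dihydro-2H-pyran-5-carboxylate F2. Pyrrolidine (1.1 equiv, CH2Cl2, 4 Å sieves) should open F2 to the vinylogous carbamate methyl (3R)-3-{2-[2-(3,4-bis(TBSO)phenyl)ethoxy]-2-oxoethyl}-5-oxo-2-(pyrrolidin-1-ylmethylidene)pentanoate F3, in which the enol is masked and no malonyl C–H, thioester or leaving group at C4 remains. Crossed aldol condensation of F3 with acetaldehyde (pyrrolidine/PhCO2H cat.) should give the enaminoester enal methyl (3S,4E)-3-{2-[2-(3,4-bis(TBSO)phenyl)ethoxy]-2-oxoethyl}-4-formyl-2-(pyrrolidin-1-ylmethylidene)hex-4-enoate F4. Hydrolysis of the enamine with dilute aqueous HCl in THF rejoins the route at 19.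

Step 13 (key oxa-Michael closure). Equilibration may leave appreciable amounts of the C2 or C3 epimers or of the 1,2-adduct lactol, and the enolate may be lost to intermolecular aldol-type oligomerisation under the amine. Fallback, setting out from 19 and returning at 21: the closure is moved from thermodynamic to kinetic, catalyst-controlled conditions. A cinchona-derived bifunctional tertiary amine–squaramide is used in toluene at −20 °C, taking whichever of the quinine- and quinidine-derived pseudoenantiomers is matched with C4. It activates the enal by hydrogen bonding and the enol by general-base catalysis, an established mode for intramolecular oxa-Michael additions. The reaction is quenched cold with acetic acid so that the kinetic ratio is kept. No new compound is made on this path (F0).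

**Further compounds**

F1 | step 11 | methyl (3R)-3-{2-[2-(3,4-bis(TBSO)phenyl)ethoxy]-2-oxoethyl}-2-[(ethylsulfanyl)carbonyl]-4-formylpent-4-enoate | COC(=O)C(C(=O)SCC)[C@@H](CC(=O)OCCc1ccc(O[Si](C)(C)C(C)(C)C)c(O[Si](C)(C)C(C)(C)C)c1)C(=C)C=O
F2 | step 12 | methyl (4R)-4-{2-[2-(3,4-bis(TBSO)phenyl)ethoxy]-2-oxoethyl}-2-hydroxy-3,4-dihydro-2H-pyran-5-carboxylate (anomers) | COC(=O)C1=COC(O)C[C@@H]1CC(=O)OCCc1ccc(O[Si](C)(C)C(C)(C)C)c(O[Si](C)(C)C(C)(C)C)c1
F3 | step 12 | methyl (3R)-3-{2-[2-(3,4-bis(TBSO)phenyl)ethoxy]-2-oxoethyl}-5-oxo-2-(pyrrolidin-1-ylmethylidene)pentanoate | COC(=O)C(=CN1CCCC1)[C@@H](CC(=O)OCCc1ccc(O[Si](C)(C)C(C)(C)C)c(O[Si](C)(C)C(C)(C)C)c1)CC=O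
F4 | step 12 | methyl (3S,4E)-3-{2-[2-(3,4-bis(TBSO)phenyl)ethoxy]-2-oxoethyl}-4-formyl-2-(pyrrolidin-1-ylmethylidene)hex-4-enoate | COC(=O)C(=CN1CCCC1)[C@@H](CC(=O)OCCc1ccc(O[Si](C)(C)C(C)(C)C)c(O[Si](C)(C)C(C)(C)C)c1)/C(C=O)=C\C
F0 | step 13 | none | none
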